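Ring B (C5–C6–C7–C8–C9–C10) is disconnected at C7–C8 by a type 1 carbonyl-ene retron: the isopropenyl-bearing C7 lies beside the C8 carbinol and 1,3 to the methylated quaternary C5, the isopulegol pattern. In one operation the cyclization closes ring B onto a finished ring A, makes C7–C8, turns a prenyl group into the C7 isopropenyl group and leaves an 8-oxygen with a C9=C10 alkene from which C8, C9 and C10 are set. The precursor is a ring A cyclohexylidene acetaldehyde (C10=C9–C8HO) with a prenyl group on quaternary C5 and the C3 silyloxy and C4 methyl stereocentres in place. The bis-Z-enoate side chain is attached last as ynoates.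

Key step: step 9

Remark: eremophilane numbering is used throughout (ring A = C1–C5, C10; ring B = C5–C10; C14 = methyl on C5; C15 = methyl on C4; β = face of C14). The sense of induction in step 3 is assigned by analogy with transfer hydrogenation of aryl ketones and would be corrected with the (S,S) ligand if the opposite alcohol formed.

Step 1
Reactants: 1 4-methoxy-3-methylphenol
Product: 2 4,4-dimethoxy-3-methylcyclohexa-2,5-dien-1-one
Conditions: PhI(OAc)2, MeOH, 0 °C to rt
Reagents that add atoms: methanol CO
Why: Hypervalent-iodine oxidative dearomatisation of a para-methoxyphenol in methanol traps the phenoxonium ion at the methoxy-bearing carbon, which should give the quinone monoketal with the methyl group on the alkene next to the ketal.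

Step 2
Reactants: 2 4,4-dimethoxy-3-methylcyclohexa-2,5-dien-1-one
Product: 3 4,4-dimethoxy-3-methylcyclohex-2-en-1-one
Conditions: H2 (1 atm), RhCl(PPh3)3 (cat.), benzene, rt
Reagents that add atoms: none
Why: Homogeneous hydrogenation with Wilkinson's catalyst should saturate the unhindered disubstituted enone alkene well before the trisubstituted methyl-bearing one and should not hydrogenolyse or aromatise the ketal.

Step 3
Reactants: 3 4,4-dimethoxy-3-methylcyclohex-2-en-1-one
Product: 4 (R)-4,4-dimethoxy-3-methylcyclohex-2-en-1-ol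
Conditions: RuCl(p-cymene)[(R,R)-TsDPEN] (cat.), KOH (cat.), i-PrOH, rt
Reagents that add atoms: none
Why: Noyori asymmetric transfer hydrogenation reduces the enone carbonyl in the 1,2 sense with the alkene in the role of the aryl group, which should set the future C3 carbinol as R.

Step 4
Reactants: 4 (R)-4,4-dimethoxy-3-methylcyclohex-2-en-1-ol
Product: 5 (R)-tert-butyl[(4,4-dimethoxy-3-methylcyclohex-2-en-1-yl)oxy]dimethylsilane
Conditions: TBSCl, imidazole, DMF, rt
Reagents that add atoms: tert-butyldimethylsilyl chloride CC(C)(C)[Si](C)(C)Cl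
Why: Imidazole-promoted silylation of the secondary allylic alcohol is routine and the dimethyl ketal is inert to these basic conditions.

Step 5
Reactants: 5 (R)-tert-butyl[(4,4-dimethoxy-3-methylcyclohex-2-en-1-yl)oxy]dimethylsilane
Product: 6 (R)-4-(tert-butyldimethylsilyloxy)-2-methylcyclohex-2-en-1-one
Conditions: PPTS (cat.), acetone/H2O, rt
Reagents that add atoms: water O
Why: The dimethyl ketal is far more acid-labile than the secondary silyl ether, so mild hydrolysis should unmask the α-methyl enone without silyl loss or elimination.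

Step 6
Reactants: 6 (R)-4-(tert-butyldimethylsilyloxy)-2-methylcyclohex-2-en-1-one; 7 prenyl bromide (1-bromo-3-methylbut-2-ene)
Product: 9 ring A ketone (2R,3R,4R)-4-(tert-butyldimethylsilyloxy)-2,3-dimethyl-2-(3-methylbut-2-en-1-yl)cyclohexan-1-one, via lithium enolate 8 (not isolated)
Conditions: Me2CuLi (from MeLi and CuI), Et2O, −78 to −20 °C; then 7, HMPA/THF, −20 °C to rt
Reagents that add atoms: lithium dimethylcuprate [Li+].C[Cu-]C; prenyl bromide 7 CC(C)=CCBr
Why: Tandem conjugate addition–enolate alkylation: the Gilman reagent should add to C4 anti to the neighbouring silyloxy group, and the regiodefined tetrasubstituted enolate should be C-alkylated by the allylic bromide (SN2) anti to the new C4 methyl group, which sets quaternary C5 with the two methyl groups cis.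

Step 7
Reactants: 9 ring A ketone; 10 vinylmagnesium bromide
Product: 11 (2R,3R,4R)-4-(tert-butyldimethylsilyloxy)-2,3-dimethyl-2-(3-methylbut-2-en-1-yl)-1-vinylcyclohexan-1-ol (carbinol configuration not controlled and not needed)
Conditions: 10, CeCl3 (anhydrous), THF, −78 to 0 °C
Reagents that add atoms: vinylmagnesium bromide 10 C=C[Mg]Br
Why: CeCl3-promoted Grignard 1,2-addition (Imamoto conditions) suppresses enolisation of the hindered α-quaternary ketone, and either carbinol epimer serves because this carbon becomes sp2 in step 8.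

Step 8
Reactants: 11 tertiary vinyl carbinol
Product: 12 (E)-2-[(2R,3R,4R)-4-(tert-butyldimethylsilyloxy)-2,3-dimethyl-2-(3-methylbut-2-en-1-yl)cyclohexylidene]acetaldehyde (CHO anti to C5) and 13 its Z isomer (CHO syn to C5), obtained and used as the mixture
Conditions: pyridinium chlorochromate [C5H5NH][CrO3Cl], 4 Å MS, CH2Cl2, rt
Reagents that add atoms: pyridinium chlorochromate [O-][Cr](=O)(=O)Cl.c1cc[nH+]cc1
Why: Babler–Dauben oxidative transposition: the tertiary chromate ester undergoes a [3,3] shift to the primary allylic chromate, which is oxidised to the conjugated aldehyde, expected as an E/Z mixture rich in 12.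

Step 9
Reactants: 12 E enal; 13 Z enal (mixture from step 8)
Product: 14 3α-(tert-butyldimethylsilyloxy)eremophila-9,11-dien-8β-ol (4β,5β-dimethyl, 7α-isopropenyl)
Conditions: Me2AlCl (1.5–2 equiv), CH2Cl2, −78 °C to rt
Reagents that add atoms: none
Why: Me2AlCl binds the aldehyde oxygen, and in the Z enal 13 the C7=C11 bond of the prenyl group attacks C8 while a methyl hydrogen on C12 passes to oxygen through a six-centre array, so C7–C8 forms and C11=C12 becomes the isopropenyl alkene; the closest known reactions are the type 1 intramolecular carbonyl-ene cyclizations of neral to isopiperitenol and of citronellal to isopulegol. Ring B (C5–C6–C7–C8–C9–C10) closes as a six-membered carbocycle by 6-exo attack of the tether-proximal alkene carbon on the carbonyl carbon, the oxygen staying outside the ring, through a half-chair fused to ring A. C7 is controlled by ring A: its equatorial C3 silyloxy and C4 methyl groups hold the C5 methyl axial on the forming ring, so the prenyl terminus must lie equatorial and the isopropenyl group ends trans to that methyl (7α); C8 is expected trans to C7 (8β) but is erased in step 10, so either epimer serves. The step needs the Z geometry, which only 13 has: 12 cannot reach C7, but its aluminium complex has allyl-cation character at the fully substituted C10, so rotation about C9–C10 should interconvert 12 and 13 on warming while cyclization drains the mixture through 13 (Curtin–Hammett). The gem-disubstituted C5, the electron-rich trisubstituted ene donor and the proton-scavenging methylaluminium reagent (methane loss from the product alkoxide) should favour the concerted ene path over Prins-type chloride capture or silyl ether loss.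

Step 10
Reactants: 14 ene product
Product: 15 3α-(tert-butyldimethylsilyloxy)eremophila-9,11-dien-8-one
Conditions: Dess–Martin periodinane, NaHCO3, CH2Cl2, 0 °C to rt
Reagents that add atoms: none
Why: Buffered Dess–Martin oxidation converts the allylic alcohol to the enone under neutral conditions, which should avoid epimerisation at C7 and migration of the isopropenyl double bond into conjugation.

Step 11
Reactants: 15 dienone
Product: 17 3α-(tert-butyldimethylsilyloxy)-8-(trimethylsilyloxy)-10αH-eremophila-8,11-diene, via lithium enolate 16 (not isolated)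
Conditions: Li, NH3(l)/THF, t-BuOH (1 equiv), −78 °C; isoprene; evaporate NH3; TMSCl, Et3N, THF, −78 to 0 °C
Reagents that add atoms: chlorotrimethylsilane C[Si](C)(C)Cl
Why: Dissolving-metal enone reduction with Stork-type enolate trapping: the C10 carbanion is protonated axially, anti to the angular methyl, to give the trans-fused decalin (10α-H), the isolated isopropenyl alkene and the silyl ether are not reduced, and the regiodefined C8–C9 enolate is captured as its silyl enol ether.

Step 12
Reactants: 17 silyl enol ether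
Product: 20 3α-(tert-butyldimethylsilyloxy)-9α-hydroxy-10αH-eremophil-11-en-8-one, via silyloxy epoxide 18 (not isolated), via silyloxy ketone 19 (not isolated)
Conditions: mCPBA (1.05 equiv), NaHCO3, CH2Cl2, −20 °C; then citric acid, MeOH, 0 °C
Reagents that add atoms: meta-chloroperoxybenzoic acid OOC(=O)c1cccc(Cl)c1
Why: Rubottom oxidation: the peracid should epoxidise the electron-rich silyl enol ether much faster than the 1,1-disubstituted alkene and from the α face, away from the C5 methyl that is 1,3-diaxial to C9, so that silyl migration and methanolysis give the equatorial 9α-hydroxy ketone.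

Step 13
Reactants: 20 hydroxy ketone
Product: 21 3α-(tert-butyldimethylsilyloxy)-10αH-eremophil-11-ene-8α,9α-diol
Conditions: LiBH(s-Bu)3 (L-Selectride, 2.5 equiv), THF, −78 °C; aq. NH4Cl
Reagents that add atoms: none
Why: The bulky trialkylborohydride approaches the C8 carbonyl along the equatorial trajectory (the axial one is blocked by the axial hydrogens on C6 and C10), which should give the axial 8α alcohol cis to the 9α hydroxyl.

Step 14
Reactants: 21 diol
Product: 22 3α-(tert-butyldimethylsilyloxy)-8α,9α-(isopropylidenedioxy)-10αH-eremophil-11-ene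
Conditions: 2,2-dimethoxypropane, PPTS (cat.), CH2Cl2, rt
Reagents that add atoms: 2,2-dimethoxypropane COC(C)(C)OC
Why: Acid-catalysed transketalisation closes a dioxolane on the cis (axial/equatorial) 8,9-diol, and PPTS should leave the silyl ether and the isopropenyl group alone.

Step 15
Reactants: 22 acetonide silyl ether
Product: 23 core alcohol 8α,9α-(isopropylidenedioxy)-10αH-eremophil-11-en-3α-ol
Conditions: TBAF, THF, rt to 40 °C
Reagents that add atoms: none
Why: Fluoride cleaves the secondary silyl ether while the acetonide is inert, which frees the C3 hydroxyl alone for acylation.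

Step 16
Reactants: 24 (S)-2-hydroxybutanoic acid
Product: 25 methyl (S)-2-hydroxybutanoate
Conditions: MeOH, H2SO4 (cat.), reflux
Reagents that add atoms: methanol CO
Why: Fischer esterification of the α-hydroxy acid does not touch the stereocentre.

Step 17
Reactants: 25 methyl (S)-2-hydroxybutanoate
Product: 26 methyl (S)-2-(tert-butyldimethylsilyloxy)butanoate
Conditions: TBSCl, imidazole, DMF, rt
Reagents that add atoms: tert-butyldimethylsilyl chloride CC(C)(C)[Si](C)(C)Cl
Why: Standard silylation of the secondary alcohol under weakly basic conditions keeps the α stereocentre.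

Step 18
Reactants: 26 methyl (S)-2-(tert-butyldimethylsilyloxy)butanoate
Product: 27 (S)-2-(tert-butyldimethylsilyloxy)butanal
Conditions: i-Bu2AlH (1.1 equiv), CH2Cl2, −78 °C; Rochelle salt
Reagents that add atoms: none
Why: At −78 °C the tetrahedral aluminium hemiacetal persists until work-up, so half-reduction to the α-silyloxy aldehyde should occur without over-reduction; the aldehyde is used at once to avoid racemisation.

Step 19
Reactants: 27 (S)-2-(tert-butyldimethylsilyloxy)butanal
Product: 28 (S)-tert-butyl[(1,1-dibromopent-1-en-3-yl)oxy]dimethylsilane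
Conditions: CBr4, PPh3, CH2Cl2, 0 °C
Reagents that add atoms: carbon tetrabromide BrC(Br)(Br)Br
Why: Corey–Fuchs dibromoolefination (Wittig reaction of the ylide formed in the flask) runs under nonbasic conditions that keep the α stereocentre.

Step 20
Reactants: 28 dibromoalkene
Product: 30 (S)-4-(tert-butyldimethylsilyloxy)hex-2-ynoic acid, via lithium acetylide 29 (not isolated)
Conditions: n-BuLi (2.1 equiv), THF, −78 to 0 °C; then CO2, −78 °C to rt; aq. HCl
Reagents that add atoms: carbon dioxide O=C=O
Why: Second stage of the Corey–Fuchs sequence: bromine–lithium exchange and elimination give the lithium acetylide, which is carboxylated by CO2.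

Step 21
Reactants: 23 core alcohol; 30 (S)-4-(tert-butyldimethylsilyloxy)hex-2-ynoic acid
Product: 31 8α,9α-(isopropylidenedioxy)-10αH-eremophil-11-en-3α-yl (S)-4-(tert-butyldimethylsilyloxy)hex-2-ynoate
Conditions: DCC, DMAP (cat.), CH2Cl2, −20 to 0 °C
Reagents that add atoms: acid 30 CC[C@H](O[Si](C)(C)C(C)(C)C)C#CC(=O)O
Why: Steglich esterification at low temperature with only catalytic DMAP limits conjugate addition to the ynoic acid, and carrying the side chain as an alkyne secures the later Z geometry.

Step 22
Reactants: 31 silyloxy ynoate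
Product: 32 8α,9α-(isopropylidenedioxy)-10αH-eremophil-11-en-3α-yl (S)-4-hydroxyhex-2-ynoate
Conditions: HF·pyridine, pyridine/THF, 0 °C to rt
Reagents that add atoms: none
Why: Buffered HF·pyridine removes the propargylic silyl ether without basic fluoride, which could isomerise the γ-oxygenated ynoate to an allene, and the acetonide should survive.

Step 23
Reactants: 32 propargylic alcohol; 33 hex-2-ynoic acid
Product: 34 8α,9α-(isopropylidenedioxy)-10αH-eremophil-11-en-3α-yl (S)-4-(hex-2-ynoyloxy)hex-2-ynoate
Conditions: DCC, DMAP (cat.), CH2Cl2, 0 °C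
Reagents that add atoms: hex-2-ynoic acid 33 CCCC#CC(=O)O
Why: Steglich esterification of the secondary propargylic alcohol under the same low-temperature conditions should leave the first ynoate and the stereocentre untouched.

Step 24
Reactants: 34 bis-ynoate acetonide
Product: 35 8α,9α-dihydroxy-10αH-eremophil-11-en-3α-yl (S)-4-(hex-2-ynoyloxy)hex-2-ynoate
Conditions: AcOH/H2O (4:1), 40 °C
Reagents that add atoms: none
Why: Aqueous acetic acid hydrolyses the dioxolane of the cis diol under conditions that should leave the two esters, the alkynes and the isopropenyl group alone.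

Step 25
Reactants: 35 bis-ynoate diol
Product: 36 CNP0271544.1, 8α,9α-dihydroxy-10αH-eremophil-11-en-3α-yl (2Z,4S)-4-[(2Z)-hex-2-enoyloxy]hex-2-enoate
Conditions: H2 (1 atm), Pd/CaCO3 poisoned with Pb(OAc)2 (Lindlar catalyst), quinoline, EtOAc, rt, monitored uptake
Reagents that add atoms: none
Why: Lindlar semihydrogenation (syn addition of hydrogen on poisoned palladium) should convert both conjugated alkynes to Z alkenes, while quinoline and monitoring prevent over-reduction and the 1,1-disubstituted isopropenyl alkene is not reduced.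

Compound list
1 | 4-methoxy-3-methylphenol | COc1ccc(O)cc1C | starting material
2 | 4,4-dimethoxy-3-methylcyclohexa-2,5-dien-1-one | COC1(OC)C=CC(=O)C=C1C | intermediate
3 | 4,4-dimethoxy-3-methylcyclohex-2-en-1-one | COC1(OC)CCC(=O)C=C1C | intermediate
4 | (R)-4,4-dimethoxy-3-methylcyclohex-2-en-1-ol | CC1=C[C@H](O)CCC1(OC)OC | intermediate
5 | (R)-tert-butyl[(4,4-dimethoxy-3-methylcyclohex-2-en-1-yl)oxy]dimethylsilane | CC1=C[C@H](O[Si](C)(C)C(C)(C)C)CCC1(OC)OC | intermediate
6 | (R)-4-(tert-butyldimethylsilyloxy)-2-methylcyclohex-2-en-1-one | CC1=C[C@H](O[Si](C)(C)C(C)(C)C)CCC1=O | intermediate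
7 | prenyl bromide | CC(C)=CCBr | starting material
8 | lithium enolate of (3R,4R)-4-(tert-butyldimethylsilyloxy)-2,3-dimethylcyclohexanone (3-methyl trans to 4-silyloxy) | CC1=C([O-])CC[C@@H](O[Si](C)(C)C(C)(C)C)[C@@H]1C.[Li+] | intermediate (not isolated)
9 | ring A ketone, (2R,3R,4R)-4-(tert-butyldimethylsilyloxy)-2,3-dimethyl-2-(3-methylbut-2-en-1-yl)cyclohexan-1-one | CC(C)=CC[C@]1(C)[C@@H](C)[C@H](O[Si](C)(C)C(C)(C)C)CCC1=O | intermediate
10 | vinylmagnesium bromide | C=C[Mg]Br | starting material
11 | (2R,3R,4R)-4-(tert-butyldimethylsilyloxy)-2,3-dimethyl-2-(3-methylbut-2-en-1-yl)-1-vinylcyclohexan-1-ol, carbinol centre undefined | CC(C)=CC[C@]1(C)[C@@H](C)[C@H](O[Si](C)(C)C(C)(C)C)CCC1(O)C=C | intermediate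
12 | ring A enal, E isomer | CC(C)=CC[C@]1(C)[C@@H](C)[C@H](O[Si](C)(C)C(C)(C)C)CC/C1=C\C=O | intermediate
13 | ring A enal, Z isomer | CC(C)=CC[C@]1(C)[C@@H](C)[C@H](O[Si](C)(C)C(C)(C)C)CC/C1=C/C=O | intermediate
14 | 3α-(tert-butyldimethylsilyloxy)eremophila-9,11-dien-8β-ol | C=C(C)[C@@H]1C[C@]2(C)[C@@H](C)[C@H](O[Si](C)(C)C(C)(C)C)CCC2=C[C@H]1O | intermediate
15 | 3α-(tert-butyldimethylsilyloxy)eremophila-9,11-dien-8-one | C=C(C)[C@@H]1C[C@]2(C)[C@@H](C)[C@H](O[Si](C)(C)C(C)(C)C)CCC2=CC1=O | intermediate
16 | lithium 8(9)-enolate of the 10αH ketone | C=C(C)[C@@H]1C[C@]2(C)[C@@H](C)[C@H](O[Si](C)(C)C(C)(C)C)CC[C@H]2C=C1[O-].[Li+] | intermediate (not isolated)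
17 | 3α-(tert-butyldimethylsilyloxy)-8-(trimethylsilyloxy)-10αH-eremophila-8,11-diene | C=C(C)[C@@H]1C[C@]2(C)[C@@H](C)[C@H](O[Si](C)(C)C(C)(C)C)CC[C@H]2C=C1O[Si](C)(C)C | intermediate
18 | 8α,9α-epoxy-8β-(trimethylsilyloxy) derivative of 17 | C=C(C)[C@@H]1C[C@]2(C)[C@@H](C)[C@H](O[Si](C)(C)C(C)(C)C)CC[C@H]2[C@@H]3O[C@]13O[Si](C)(C)C | intermediate (not isolated)
19 | 3α-(tert-butyldimethylsilyloxy)-9α-(trimethylsilyloxy)-10αH-eremophil-11-en-8-one | C=C(C)[C@@H]1C[C@]2(C)[C@@H](C)[C@H](O[Si](C)(C)C(C)(C)C)CC[C@H]2[C@H](O[Si](C)(C)C)C1=O | intermediate (not isolated)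
20 | 3α-(tert-butyldimethylsilyloxy)-9α-hydroxy-10αH-eremophil-11-en-8-one | C=C(C)[C@@H]1C[C@]2(C)[C@@H](C)[C@H](O[Si](C)(C)C(C)(C)C)CC[C@H]2[C@H](O)C1=O | intermediate
21 | 3α-(tert-butyldimethylsilyloxy)-10αH-eremophil-11-ene-8α,9α-diol | C=C(C)[C@@H]1C[C@]2(C)[C@@H](C)[C@H](O[Si](C)(C)C(C)(C)C)CC[C@H]2[C@H](O)[C@@H]1O | intermediate
22 | 8α,9α-acetonide of 21 | C=C(C)[C@@H]1C[C@]2(C)[C@@H](C)[C@H](O[Si](C)(C)C(C)(C)C)CC[C@H]2[C@H](OC(C)(C)O3)[C@@H]13 | intermediate
23 | core alcohol, 8α,9α-(isopropylidenedioxy)-10αH-eremophil-11-en-3α-ol | C=C(C)[C@@H]1C[C@]2(C)[C@@H](C)[C@H](O)CC[C@H]2[C@H](OC(C)(C)O3)[C@@H]13 | intermediate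
24 | (S)-2-hydroxybutanoic acid | CC[C@H](O)C(=O)O | starting material
25 | methyl (S)-2-hydroxybutanoate | CC[C@H](O)C(=O)OC | intermediate
26 | methyl (S)-2-(tert-butyldimethylsilyloxy)butanoate | CC[C@H](O[Si](C)(C)C(C)(C)C)C(=O)OC | intermediate
27 | (S)-2-(tert-butyldimethylsilyloxy)butanal | CC[C@H](O[Si](C)(C)C(C)(C)C)C=O | intermediate
28 | (S)-tert-butyl[(1,1-dibromopent-1-en-3-yl)oxy]dimethylsilane | CC[C@H](O[Si](C)(C)C(C)(C)C)C=C(Br)Br | intermediate
29 | lithium (S)-3-(tert-butyldimethylsilyloxy)pent-1-yn-1-ide | CC[C@H](O[Si](C)(C)C(C)(C)C)C#C[Li] | intermediate (not isolated)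
30 | (S)-4-(tert-butyldimethylsilyloxy)hex-2-ynoic acid | CC[C@H](O[Si](C)(C)C(C)(C)C)C#CC(=O)O | intermediate
31 | C3 silyloxy-ynoate ester of the core | C=C(C)[C@@H]1C[C@]2(C)[C@@H](C)[C@H](OC(=O)C#C[C@H](CC)O[Si](C)(C)C(C)(C)C)CC[C@H]2[C@H](OC(C)(C)O3)[C@@H]13 | intermediate
32 | C3 (S)-4-hydroxyhex-2-ynoate ester of the core | C=C(C)[C@@H]1C[C@]2(C)[C@@H](C)[C@H](OC(=O)C#C[C@H](CC)O)CC[C@H]2[C@H](OC(C)(C)O3)[C@@H]13 | intermediate
33 | hex-2-ynoic acid | CCCC#CC(=O)O | starting material
34 | bis-ynoate acetonide | C=C(C)[C@@H]1C[C@]2(C)[C@@H](C)[C@H](OC(=O)C#C[C@H](CC)OC(=O)C#CCCC)CC[C@H]2[C@H](OC(C)(C)O3)[C@@H]13 | intermediate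
35 | bis-ynoate 8α,9α-diol | C=C(C)[C@@H]1C[C@]2(C)[C@@H](C)[C@H](OC(=O)C#C[C@H](CC)OC(=O)C#CCCC)CC[C@H]2[C@H](O)[C@@H]1O | intermediate
36 | CNP0271544.1 | C=C(C)[C@@H]1C[C@]2(C)[C@@H](C)[C@H](OC(=O)/C=C\[C@H](CC)OC(=O)/C=C\CCC)CC[C@H]2[C@H](O)[C@@H]1O | target

Total step count: 25. Longest linear sequence: 20 steps (steps 1–15, then 21–25); the side-chain acid takes 5 steps (16–20) off the main line.

Steps most likely to fail

Step 9. The E enal may not equilibrate to the reactive Z isomer fast enough under the Lewis acid, or ionic pathways (chloride capture at C11, alkene migration, silyl ether loss) may outrun the concerted ene process. The fallback removes the geometric requirement and sets out from the 12/13 mixture. The mixture is deconjugated through its dienolate (KHMDS, THF, −78 °C, then AcOH at −78 °C; kinetic α-protonation) to the β,γ-unsaturated aldehyde 2-[(4R,5R,6R)-4-(tert-butyldimethylsilyloxy)-5,6-dimethyl-6-(3-methylbut-2-en-1-yl)cyclohex-1-en-1-yl]acetaldehyde F1, whose CH2CHO arm rotates freely. Me2AlCl then effects the citronellal-type ene closure to 3α-(tert-butyldimethylsilyloxy)eremophila-1(10),11-dien-8β-ol F2. Dess–Martin oxidation gives the β,γ-enone 3α-(tert-butyldimethylsilyloxy)eremophila-1(10),11-dien-8-one F3. Mild acid (oxalic acid, EtOH) then moves the C1=C10 bond into conjugation, as in the isomerisation of β,γ- to α,β-unsaturated 3-keto steroids, and the route is rejoined at 15.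

Step 6. The prenyl group has to enter anti to the C4 methyl but syn to the C3 silyloxy group, so facial selectivity may be poor; the hindered tetrasubstituted enolate may also alkylate sluggishly or on oxygen. The fallback sets out from 6 and puts C5 under catalyst control. After the same cuprate addition, enolate 8 is trapped with allyl chloroformate as the allyl enol carbonate allyl (3R,4R)-4-(tert-butyldimethylsilyloxy)-2,3-dimethylcyclohex-1-en-1-yl carbonate F4. Decarboxylative allylation with Pd2(dba)3 and the t-BuPHOX enantiomer that reinforces delivery anti to the C4 methyl gives (2R,3R,4R)-2-allyl-4-(tert-butyldimethylsilyloxy)-2,3-dimethylcyclohexan-1-one F5. Cross-metathesis with 2-methylbut-2-ene (second-generation Grubbs catalyst RuCl2(=CHPh)(PCy3)(H2IMes)) turns allyl into prenyl and returns to 9.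

Step 8. The hindered tertiary chromate may rearrange slowly, and the acidic chromium reagent may trigger uncontrolled cyclization of the prenyl group onto the nascent enal or over-oxidation. The fallback is oxidant-free and sets out from ketone 9. (Z)-2-Ethoxyvinyllithium (from (Z)-1-bromo-2-ethoxyethene and n-BuLi, THF, −78 °C) is added to give the carbinol (2R,3R,4R)-4-(tert-butyldimethylsilyloxy)-1-[(Z)-2-ethoxyvinyl]-2,3-dimethyl-2-(3-methylbut-2-en-1-yl)cyclohexan-1-ol F6. Dilute HCl in THF then hydrolyses the enol ether with allylic transposition and loss of water, which returns the enal mixture 12/13.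

Further compounds
F1 | step 9 | 2-[(4R,5R,6R)-4-(tert-butyldimethylsilyloxy)-5,6-dimethyl-6-(3-methylbut-2-en-1-yl)cyclohex-1-en-1-yl]acetaldehyde | CC(C)=CC[C@]1(C)[C@@H](C)[C@H](O[Si](C)(C)C(C)(C)C)CC=C1CC=O
F2 | step 9 | 3α-(tert-butyldimethylsilyloxy)eremophila-1(10),11-dien-8β-ol | C=C(C)[C@@H]1C[C@]2(C)[C@@H](C)[C@H](O[Si](C)(C)C(C)(C)C)CC=C2C[C@H]1O
F3 | step 9 | 3α-(tert-butyldimethylsilyloxy)eremophila-1(10),11-dien-8-one | C=C(C)[C@@H]1C[C@]2(C)[C@@H](C)[C@H](O[Si](C)(C)C(C)(C)C)CC=C2CC1=O
F4 | step 6 | allyl (3R,4R)-4-(tert-butyldimethylsilyloxy)-2,3-dimethylcyclohex-1-en-1-yl carbonate | CC1=C(OC(=O)OCC=C)CC[C@@H](O[Si](C)(C)C(C)(C)C)[C@@H]1C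
F5 | step 6 | (2R,3R,4R)-2-allyl-4-(tert-butyldimethylsilyloxy)-2,3-dimethylcyclohexan-1-one | C=CC[C@]1(C)[C@@H](C)[C@H](O[Si](C)(C)C(C)(C)C)CCC1=O
F6 | step 8 | (2R,3R,4R)-4-(tert-butyldimethylsilyloxy)-1-[(Z)-2-ethoxyvinyl]-2,3-dimethyl-2-(3-methylbut-2-en-1-yl)cyclohexan-1-ol, carbinol centre undefined | CC(C)=CC[C@]1(C)[C@@H](C)[C@H](O[Si](C)(C)C(C)(C)C)CCC1(O)/C=C\OCC
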